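**Plan**

Numbering used throughout: C6 is the spiro carbon; ring A is C1(=CH2)–C2(=O)–C3=C4–C5(CH3)2–C6; ring B is C6–C7H2–C8H(Br)–C9(CH3)(Cl)–C10H2–C11H(OAc).
Late cuts: the C1 methylene and the C2 ketone are removed from ring A (methylenation, allylic oxidation), then the acetate and the trans Br/Cl pair from ring B (bromochlorination of a C8=C9 alkene next to a free C11 hydroxyl); that alkene and hydroxyl are traced to a ring B enone (C8=O, C9=C10).
Key cut: ring B is opened at C8–C9 and C10–C11, which excises a two-carbon alkyne unit (C9 with its methyl, C10) and leaves a spiro-fused cyclobutanone with C8 as the carbonyl carbon.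
Enabling feature: C6 carries two CH2 arms (C7, C11) that are identical until C11 is oxidised, so in 5,5-dimethylspiro[3.5]non-6-en-2-one the C8–C7 and C8–C11 bonds are enantiotopic; inserting the alkyne into one of them builds ring B and makes C6, which sits next to the quaternary C5, a stereocentre.
Forward order: ring A from 2,2-dimethylcyclohexane-1,3-dione, exocyclic alkene, ketene [2+2] to the four-membered ring, ring expansion to ring B, C11 hydroxylation, alkene transposition, Br/Cl, then the ring A dienone.
Stereochemistry: C6 from the chiral nickel catalyst; C11 from axial peracid attack anti to C5; C9 from chloride delivered by titanium cis to O11; C8 from anti opening of the bromonium ion.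

Key step: step 6

Assumption: 2,2-dimethylcyclohexane-1,3-dione and 1-(trimethylsilyl)propyne are taken as commercial; locants in names follow the numbering above, not lowest-locant rules.

**Route**

Step 1
Reactants: 1 2,2-dimethylcyclohexane-1,3-dione
Product: 3 6,6-dimethyl-5-oxocyclohex-1-en-1-yl trifluoromethanesulfonate, via potassium enolate 2 (not isolated)
Conditions: KN(SiMe3)2 (1.0 equiv), THF, −78 °C; then PhNTf2, −78 °C to 0 °C
Reagents that add atoms: N-phenylbis(trifluoromethanesulfonimide), O=S(=O)(N(c1ccccc1)S(=O)(=O)C(F)(F)F)C(F)(F)F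
Why: One equivalent of base should convert one of the two equivalent ketones into enolate 2, which resists a second deprotonation, and O-sulfonylation gives the vinyl triflate (enol triflate formation); no stereocentre is formed.

Step 2
Reactants: 3 6,6-dimethyl-5-oxocyclohex-1-en-1-yl trifluoromethanesulfonate
Product: 4 2,2-dimethylcyclohex-3-en-1-one
Conditions: Pd(OAc)2 (cat.), PPh3, HCO2H, Bu3N, DMF, 60 °C
Reagents that add atoms: none
Why: Palladium-catalysed formate reduction of a vinyl triflate replaces OTf by H, and the β,γ-unsaturated ketone cannot move into conjugation because the carbon between alkene and carbonyl is quaternary; no stereocentre is formed.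

Step 3
Reactants: 4 2,2-dimethylcyclohex-3-en-1-one
Product: 5 3,3-dimethyl-4-methylidenecyclohex-1-ene
Conditions: Ph3PCH3Br, KOtBu, toluene, 0 °C to 90 °C
Reagents that add atoms: methyltriphenylphosphonium bromide, C[P+](c1ccccc1)(c1ccccc1)c1ccccc1.[Br-]
Why: Wittig methylenation with salt-free methylidenetriphenylphosphorane at elevated temperature should olefinate the hindered α,α-dimethyl ketone; no stereocentre is formed.

Step 4
Reactants: 5 3,3-dimethyl-4-methylidenecyclohex-1-ene
Product: 6 racemic 1,1-dichloro-5,5-dimethylspiro[3.5]non-6-en-2-one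
Conditions: Cl3CCOCl, activated Zn dust, POCl3, Et2O, reflux
Reagents that add atoms: trichloroacetyl chloride, ClC(Cl)(Cl)C(Cl)=O
Why: [2+2] cycloaddition of dichloroketene, made in the flask, with the 1,1-disubstituted exocyclic alkene, which is more nucleophilic than the cis-disubstituted ring alkene; the ketene carbonyl carbon bonds to the CH2 terminus so the carbonyl ends opposite the spiro carbon, and the spiro stereocentre forms as a racemate that step 5 erases.

Step 5
Reactants: 6 racemic 1,1-dichloro-5,5-dimethylspiro[3.5]non-6-en-2-one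
Product: 7 5,5-dimethylspiro[3.5]non-6-en-2-one
Conditions: Zn dust, AcOH, 50 °C
Reagents that add atoms: none
Why: Zinc reduction of the α,α-dichloroketone (reductive dehalogenation) removes both chlorines, which makes the ketone achiral and its two α-CH2 groups enantiotopic.

Step 6
Reactants: 7 5,5-dimethylspiro[3.5]non-6-en-2-one; 8 1-(trimethylsilyl)propyne
Product: 9 (6S)-5,5,9-trimethyl-10-(trimethylsilyl)spiro[5.5]undeca-3,9-dien-8-one
Conditions: Ni(cod)2 (10 mol%), BINOL-derived bis(1-phenylethyl)phosphoramidite (single antipode, 20 mol%), toluene, 90 °C, slow addition of 8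
Reagents that add atoms: none
Why: Proposed new method: zerovalent nickel should couple the C8 carbonyl and alkyne 8 by oxidative cyclisation to an oxanickelacyclopentene (new C8–C9 bond, silicon-bearing carbon on nickel), β-carbon elimination then opens the strained four-membered ring by moving one α-CH2 to nickel, and C(sp2)–C(sp3) reductive elimination from the seven-membered nickelacycle forms C10–C11 and releases the enone. The closest known reaction types are the racemic nickel/trialkylphosphine-catalysed intermolecular insertion of internal alkynes into 3,3-disubstituted cyclobutanones and the enantioselective intramolecular olefin insertion into such cyclobutanones under nickel/chiral phosphoramidite catalysis; the enantioselective intermolecular case is the new element. Ring B is closed as a formal [4+2] ring expansion of the cyclobutanone (C8, C7, C6, C11 plus the two alkyne carbons), not by cyclisation of a chain. The only new stereocentre, C6, arises because the C8–C7 and C8–C11 bonds of 7 are enantiotopic and the chiral ligand on nickel decides which one migrates; the ligand antipode that gives 9 is to be found by screening. The step needs alkyne regioselectivity (methyl-bearing carbon to C8), which the silyl group should secure by taking the nickel-bound position, chemoselectivity over the ring A alkene, which is shielded by the C5 gem-dimethyl group and cannot reach the metallacycle, and enantiotopic-bond selection, which is helped by the large steric difference between C5(CH3)2 and C1H2 on the two sides of C6.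

Step 7
Reactants: 9 (6S)-5,5,9-trimethyl-10-(trimethylsilyl)spiro[5.5]undeca-3,9-dien-8-one
Product: 10 (6R)-5,5,9-trimethylspiro[5.5]undeca-3,9-dien-8-one
Conditions: Bu4NF·3H2O, DMSO, 80 °C
Reagents that add atoms: none
Why: Fluoride attacks silicon and water protonates C10 (protodesilylation of an alkenylsilane); C6 is untouched and its descriptor changes only because the priorities change.

Step 8
Reactants: 10 (6R)-5,5,9-trimethylspiro[5.5]undeca-3,9-dien-8-one
Product: 11 (6S)-5,5,9-trimethylspiro[5.5]undeca-3,8,10-trien-8-yl acetate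
Conditions: isopropenyl acetate, TsOH (cat.), reflux
Reagents that add atoms: isopropenyl acetate, CC(=C)OC(C)=O
Why: Acid-catalysed enol acetylation under equilibrating conditions should give the through-conjugated dienyl acetate by loss of a γ-hydrogen from C11, as in the conversion of steroidal 4-en-3-ones into 3,5-dienyl acetates; no stereocentre is formed.

Step 9
Reactants: 11 (6S)-5,5,9-trimethylspiro[5.5]undeca-3,8,10-trien-8-yl acetate
Product: 12 (6R,11S)-11-hydroxy-5,5,9-trimethylspiro[5.5]undeca-3,9-dien-8-one
Conditions: mCPBA (1.0 equiv), dioxane/H2O, 0 °C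
Reagents that add atoms: 3-chloroperoxybenzoic acid, OOC(=O)c1cccc(Cl)c1
Why: The peracid should attack the electron-rich terminal carbon C11 of the dienyl acetate and the acetate then collapses to the enone (γ-hydroxylation of a dienyl acetate, a vinylogous Rubottom-type oxidation); attack is expected axially and anti to the C6–C5 bond, away from the gem-dimethyl carbon, which places the hydroxyl cis to C1 (11S).

Step 10
Reactants: 12 (6R,11S)-11-hydroxy-5,5,9-trimethylspiro[5.5]undeca-3,9-dien-8-one
Product: 13 (6R,11S)-N'-(11-hydroxy-5,5,9-trimethylspiro[5.5]undeca-3,9-dien-8-ylidene)-4-methylbenzenesulfonohydrazide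
Conditions: TsNHNH2, MeOH, rt
Reagents that add atoms: 4-methylbenzenesulfonohydrazide, Cc1ccc(cc1)S(=O)(=O)NN
Why: Condensation of the enone carbonyl with tosylhydrazide (hydrazone formation) under near-neutral conditions should leave the γ-hydroxy enone and both stereocentres intact.

Step 11
Reactants: 13 (6R,11S)-N'-(11-hydroxy-5,5,9-trimethylspiro[5.5]undeca-3,9-dien-8-ylidene)-4-methylbenzenesulfonohydrazide
Product: 16 (6R,11S)-5,5,9-trimethylspiro[5.5]undeca-3,8-dien-11-ol, via N-alkyl tosylhydrazine 14 (not isolated), via allylic diazene 15 (not isolated)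
Conditions: catecholborane (3 equiv), CHCl3, 0 °C; then NaOAc·3H2O, reflux
Reagents that add atoms: none
Why: Catecholborane adds hydride to C=N, acetate-induced loss of sulfinate gives the allylic diazene, and its retro-ene loss of N2 delivers hydrogen to C10 and moves the double bond to C8=C9 (reductive 1,3-transposition of an enone tosylhydrazone); C6 and C11 are not affected.

Step 12
Reactants: 16 (6R,11S)-5,5,9-trimethylspiro[5.5]undeca-3,8-dien-11-ol
Product: 17 (6R,8R,9R,11S)-8-bromo-9-chloro-5,5,9-trimethylspiro[5.5]undec-3-en-11-ol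
Conditions: NBS, ClTi(OiPr)3, chiral tridentate Schiff-base ligand (matched antipode, 20 mol%), hexanes/CH2Cl2, −20 °C
Reagents that add atoms: N-bromosuccinimide, O=C1CCC(=O)N1Br; chlorotitanium triisopropoxide, CC(C)O[Ti](Cl)(OC(C)C)OC(C)C
Why: Titanium binds the C11 alkoxide and should hand chloride to the tertiary C9 on the same face through a six-membered transition state, so only the bromonium ion on the opposite face (also the face anti to the axial C1 of ring A) is opened, which puts chlorine cis to O11 (9R) and bromine trans to chlorine (8R) and keeps NBS away from the ring A alkene (titanium-alkoxide-directed bromochlorination of an alkenol).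

Step 13
Reactants: 17 (6R,8R,9R,11S)-8-bromo-9-chloro-5,5,9-trimethylspiro[5.5]undec-3-en-11-ol
Product: 18 (6R,8R,9R,11S)-8-bromo-9-chloro-5,5,9-trimethylspiro[5.5]undec-3-en-11-yl acetate
Conditions: Ac2O, pyridine, DMAP (cat.), CH2Cl2, rt
Reagents that add atoms: acetic anhydride, CC(=O)OC(C)=O
Why: DMAP-catalysed acylation of the equatorial secondary alcohol should proceed with retention at C11, and the mild base should not eliminate the halides.

Step 14
Reactants: 18 (6R,8R,9R,11S)-8-bromo-9-chloro-5,5,9-trimethylspiro[5.5]undec-3-en-11-yl acetate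
Product: 19 (6R,8R,9R,11S)-8-bromo-9-chloro-5,5,9-trimethyl-2-oxospiro[5.5]undec-3-en-11-yl acetate
Conditions: CrO3, 3,5-dimethylpyrazole, CH2Cl2, −20 °C
Reagents that add atoms: chromium trioxide, O=[Cr](=O)=O
Why: Allylic oxidation with CrO3/3,5-dimethylpyrazole should give the enone C2(=O)–C3=C4, because C2 is the only allylic CH2 in the molecule (C5 is quaternary and ring B is now saturated); the stereocentres are not touched.

Step 15
Reactants: 19 (6R,8R,9R,11S)-8-bromo-9-chloro-5,5,9-trimethyl-2-oxospiro[5.5]undec-3-en-11-yl acetate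
Product: 21 (6R,8R,9R,11S)-8-bromo-9-chloro-5,5,9-trimethyl-1-methylidene-2-oxospiro[5.5]undec-3-en-11-yl acetate, via Mannich base 20 (not isolated)
Conditions: (CH2O)n, PhNHMe·CF3CO2H, THF, reflux
Reagents that add atoms: paraformaldehyde (formaldehyde unit), C=O
Why: Acid-mediated Mannich reaction with formaldehyde at C1, the only enolisable position of the enone (C5 and C6 are quaternary), followed by loss of the amine from 20 should give the exocyclic methylene (direct α-methylenation of a ketone) under non-basic conditions that spare the bromide, the chloride and the acetate.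

**Compound list**

1 | 2,2-dimethylcyclohexane-1,3-dione | CC1(C)C(=O)CCCC1=O | starting material
2 | potassium enolate of 1 | CC1(C)C(=O)CCC=C1[O-].[K+] | intermediate
3 | 6,6-dimethyl-5-oxocyclohex-1-en-1-yl trifluoromethanesulfonate | CC1(C)C(=O)CCC=C1OS(=O)(=O)C(F)(F)F | intermediate
4 | 2,2-dimethylcyclohex-3-en-1-one | CC1(C)C=CCCC1=O | intermediate
5 | 3,3-dimethyl-4-methylidenecyclohex-1-ene | C=C1CCC=CC1(C)C | intermediate
6 | racemic 1,1-dichloro-5,5-dimethylspiro[3.5]non-6-en-2-one | ClC1(Cl)C(=O)CC12CCC=CC2(C)C | intermediate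
7 | 5,5-dimethylspiro[3.5]non-6-en-2-one (achiral) | O=C1CC2(C1)CCC=CC2(C)C | intermediate
8 | 1-(trimethylsilyl)propyne | CC#C[Si](C)(C)C | starting material
9 | (6S)-5,5,9-trimethyl-10-(trimethylsilyl)spiro[5.5]undeca-3,9-dien-8-one | C1CC=CC(C)(C)[C@]12CC(=O)C(C)=C([Si](C)(C)C)C2 | intermediate
10 | (6R)-5,5,9-trimethylspiro[5.5]undeca-3,9-dien-8-one | C1CC=CC(C)(C)[C@]12CC(=O)C(C)=CC2 | intermediate
11 | (6S)-5,5,9-trimethylspiro[5.5]undeca-3,8,10-trien-8-yl acetate | C1CC=CC(C)(C)[C@]12CC(OC(C)=O)=C(C)C=C2 | intermediate
12 | (6R,11S)-11-hydroxy-5,5,9-trimethylspiro[5.5]undeca-3,9-dien-8-one | C1CC=CC(C)(C)[C@]12CC(=O)C(C)=C[C@@H]2O | intermediate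
13 | tosylhydrazone of 12 at C8 | C1CC=CC(C)(C)[C@]12CC(=NNS(=O)(=O)c3ccc(C)cc3)C(C)=C[C@@H]2O | intermediate
14 | N-alkyl tosylhydrazine (C8–H, C8–NH–NHTs; C8 configuration not defined) | C1CC=CC(C)(C)[C@]12CC(NNS(=O)(=O)c3ccc(C)cc3)C(C)=C[C@@H]2O | intermediate
15 | allylic diazene (C8–N=NH; C8 configuration not defined) | C1CC=CC(C)(C)[C@]12CC(N=N)C(C)=C[C@@H]2O | intermediate
16 | (6R,11S)-5,5,9-trimethylspiro[5.5]undeca-3,8-dien-11-ol | C1CC=CC(C)(C)[C@]12CC=C(C)C[C@@H]2O | intermediate
17 | (6R,8R,9R,11S)-8-bromo-9-chloro-5,5,9-trimethylspiro[5.5]undec-3-en-11-ol | C1CC=CC(C)(C)[C@]12C[C@@H](Br)[C@](C)(Cl)C[C@@H]2O | intermediate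
18 | (6R,8R,9R,11S)-8-bromo-9-chloro-5,5,9-trimethylspiro[5.5]undec-3-en-11-yl acetate | C1CC=CC(C)(C)[C@]12C[C@@H](Br)[C@](C)(Cl)C[C@@H]2OC(C)=O | intermediate
19 | (6R,8R,9R,11S)-8-bromo-9-chloro-5,5,9-trimethyl-2-oxospiro[5.5]undec-3-en-11-yl acetate | C1C(=O)C=CC(C)(C)[C@]12C[C@@H](Br)[C@](C)(Cl)C[C@@H]2OC(C)=O | intermediate
20 | Mannich base of 19 (C1–CH2–N(CH3)Ph; C1 configuration not defined) | CN(c3ccccc3)CC1C(=O)C=CC(C)(C)[C@]12C[C@@H](Br)[C@](C)(Cl)C[C@@H]2OC(C)=O | intermediate
21 | (6R,8R,9R,11S)-8-bromo-9-chloro-5,5,9-trimethyl-1-methylidene-2-oxospiro[5.5]undec-3-en-11-yl acetate | C=C1C(=O)C=CC(C)(C)[C@]12C[C@@H](Br)[C@](C)(Cl)C[C@@H]2OC(C)=O | target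

**Summary and risks**

Total step count: 15. Longest linear sequence: 15 steps (1 to 21); alkyne 8 enters at step 6.

Steps most likely to fail:

Step 6. The chiral ligand may discriminate poorly between the enantiotopic C8–C7 and C8–C11 bonds, or may slow the oxidative cyclisation so that alkyne oligomerisation takes over. The fallback sets out from 7 and uses the established achiral insertion (Ni(cod)2, PCy3, toluene, 100 °C), which should give racemic 5,5,9-trimethyl-10-(trimethylsilyl)spiro[5.5]undeca-3,9-dien-8-one F1. Steps 7 to 9 are then run on the racemate and should give racemic enone F2, racemic dienyl acetate F3 and racemic hydroxy enone F4. F4 is esterified with (S)-O-methylmandelic acid (DCC, DMAP) and the two diastereomeric esters are separated by chromatography. The ester of the (6R,11S) alcohol, mandelate F5, is kept and the ester of the (6S,11R) alcohol, mandelate F6, is set aside. Mild methanolysis of F5 (K2CO3, MeOH, 0 °C) comes back to the route at 12.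

Step 12. The bromonium ion may be opened without the help of titanium, which would put chloride on the wrong face of C9 or at C8, or NBS may attack the ring A alkene. The fallback sets out from 16: acetylation first (Ac2O, pyridine, DMAP) should give (6R,11S)-5,5,9-trimethylspiro[5.5]undeca-3,8-dien-11-yl acetate F7. A non-directed anti addition with Bu4NBrCl2 (CH2Cl2, −20 °C) then relies on steric control only: bromonium on the face anti to the axial C1, chloride to the tertiary C9. It comes back to the route at 18, and step 13 is no longer needed.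

Step 9. The peracid may show poor facial selectivity at C11, or may oxidise the enol acetate double bond C8=C9 instead. The fallback sets out from 11: if the main product is the 11-epimer, (6R,11R)-11-hydroxy-5,5,9-trimethylspiro[5.5]undeca-3,9-dien-8-one F8, it is inverted by a Mitsunobu reaction (4-nitrobenzoic acid, PPh3, DIAD, toluene) to (6R,11S)-5,5,9-trimethyl-8-oxospiro[5.5]undeca-3,9-dien-11-yl 4-nitrobenzoate F9, and methanolysis (K2CO3, MeOH) comes back to the route at 12.

Further compounds
F1 | step 6 | racemic 5,5,9-trimethyl-10-(trimethylsilyl)spiro[5.5]undeca-3,9-dien-8-one | C1CC=CC(C)(C)C12CC(=O)C(C)=C([Si](C)(C)C)C2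
F2 | step 6 | racemic 5,5,9-trimethylspiro[5.5]undeca-3,9-dien-8-one | C1CC=CC(C)(C)C12CC(=O)C(C)=CC2
F3 | step 6 | racemic 5,5,9-trimethylspiro[5.5]undeca-3,8,10-trien-8-yl acetate | C1CC=CC(C)(C)C12CC(OC(C)=O)=C(C)C=C2
F4 | step 6 | racemic (6R*,11S*)-11-hydroxy-5,5,9-trimethylspiro[5.5]undeca-3,9-dien-8-one (both enantiomers) | C1CC=CC(C)(C)[C@]12CC(=O)C(C)=C[C@@H]2O.C1CC=CC(C)(C)[C@@]12CC(=O)C(C)=C[C@H]2O
F5 | step 6 | (6R,11S)-5,5,9-trimethyl-8-oxospiro[5.5]undeca-3,9-dien-11-yl (S)-2-methoxy-2-phenylacetate | C1CC=CC(C)(C)[C@]12CC(=O)C(C)=C[C@@H]2OC(=O)[C@@H](OC)c1ccccc1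
F6 | step 6 | (6S,11R)-5,5,9-trimethyl-8-oxospiro[5.5]undeca-3,9-dien-11-yl (S)-2-methoxy-2-phenylacetate | C1CC=CC(C)(C)[C@@]12CC(=O)C(C)=C[C@H]2OC(=O)[C@@H](OC)c1ccccc1
F7 | step 12 | (6R,11S)-5,5,9-trimethylspiro[5.5]undeca-3,8-dien-11-yl acetate | C1CC=CC(C)(C)[C@]12CC=C(C)C[C@@H]2OC(C)=O
F8 | step 9 | (6R,11R)-11-hydroxy-5,5,9-trimethylspiro[5.5]undeca-3,9-dien-8-one | C1CC=CC(C)(C)[C@]12CC(=O)C(C)=C[C@H]2O
F9 | step 9 | (6R,11S)-5,5,9-trimethyl-8-oxospiro[5.5]undeca-3,9-dien-11-yl 4-nitrobenzoate | C1CC=CC(C)(C)[C@]12CC(=O)C(C)=C[C@@H]2OC(=O)c1ccc(cc1)[N+](=O)[O-]
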